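**Plan** (lactone locants O1, C2(=O), C3, C4, C5, C6; C1' is the first carbon of the chain on C3)
1. Retrosynthesis: after the protecting-group trades, cut the lactone at C2(=O)–C3. C2 becomes CO and O1–C2 goes with it, which gives the open-chain (R)-3,4-dien-1-ol 19. Cut C6–alkenyl carbon to give alkenyl bromide 9 and allenic Weinreb amide 15. Cut the side-chain C=C that bears CH2OAc (bromo-HWE) back to nerol, and cut C4–C5 (Johnson–Claisen) back to a propargylic alcohol.
2. Enabling feature: ring C4=C3 plus the C1' methylene of the 4-methylpent-3-enyl chain is a hydrogenated allene. Its central carbon is C3, which a carbonyl held on O1 can reach through a six-membered closure. Ring, C=O, ring alkene and α-branch therefore all come from allene + CO.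
3. Forward order: west half 9, east half 15, union by alkenyllithium acylation and ketone reduction. The dihydropyranone (the only ring) is then closed on the complete chain, followed by TBS-to-acetate exchange and final desilylation.
4. Stereochemistry: C6 (R) comes from a CBS reduction. The Z allylic-alcohol alkene comes from nerol. The E alkene bearing CH2OAc comes from an E-selective bromo-HWE and is kept with retention through Br–Li exchange. The ring alkene geometry is set by the ring.

Key step: step 14

Assumption: 12 is racemic, and 14, 15 and 17–19 are carried as mixtures at the allene axis. Step 14 erases this element, so their SMILES leave it open.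

**Step 1**
Reactants: 1 nerol
Product: 2 neryl tert-butyldiphenylsilyl ether
Conditions: TBDPSCl, imidazole, DMF, 0 to 23 °C
Reagents that add atoms: tert-butylchlorodiphenylsilane, CC(C)(C)[Si](Cl)(c1ccccc1)c1ccccc1
Why: Standard silylation of a primary allylic alcohol; nerol supplies the Z trisubstituted alkene ready-made, and the robust silyl ether should last until step 17.

**Step 2**
Reactants: 2 neryl tert-butyldiphenylsilyl ether
Product: 3 6,7-epoxyneryl tert-butyldiphenylsilyl ether (racemic)
Conditions: mCPBA (1.0 equiv), CH2Cl2, −20 to 0 °C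
Reagents that add atoms: 3-chloroperoxybenzoic acid, OOC(=O)c1cccc(Cl)c1
Why: Prilezhaev epoxidation should pick the electron-richer isopropylidene alkene over the allylic-ether alkene, which is inductively deactivated and screened by the silyl group; the new stereocentre is erased in step 3.

**Step 3**
Reactants: 3 6,7-epoxyneryl tert-butyldiphenylsilyl ether
Product: 4 (4Z)-6-(tert-butyldiphenylsilyloxy)-4-methylhex-4-enal
Conditions: H5IO6, THF–Et2O, 0 °C
Reagents that add atoms: none
Why: Periodic acid opens the epoxide and cleaves the glycol in one pot (Malaprade-type cleavage) without touching the remaining alkene or the silyl ether.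

**Step 4**
Reactants: 5 methyl bis(2,2,2-trifluoroethyl)phosphonoacetate
Product: 6 methyl bromo[bis(2,2,2-trifluoroethoxy)phosphoryl]acetate (racemic)
Conditions: NaH, THF, 0 °C; Br2 (1.0 equiv), −78 °C
Reagents that add atoms: bromine, BrBr
Why: Electrophilic α-bromination of the stabilised phosphonate carbanion; traces of non- and dibrominated phosphonate should be harmless because halogen exchange among the phosphonate anions under the base of step 5 funnels them into the monobromo carbanion.

**Step 5**
Reactants: 4 (4Z)-6-(tert-butyldiphenylsilyloxy)-4-methylhex-4-enal; 6 methyl bromo[bis(2,2,2-trifluoroethoxy)phosphoryl]acetate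
Product: 7 methyl (2E,6Z)-2-bromo-8-(tert-butyldiphenylsilyloxy)-6-methylocta-2,6-dienoate
Conditions: tBuOK, 18-crown-6, THF, −78 °C
Reagents that add atoms: none
Why: Horner–Wadsworth–Emmons olefination of the Still–Gennari type; the electron-poor phosphonate under dissociating conditions should place the ester cis to the chain, giving the (E)-α-bromoacrylate and so the geometry of the alkene that will carry CH2OAc.

**Step 6**
Reactants: 7 methyl (2E,6Z)-2-bromo-8-(tert-butyldiphenylsilyloxy)-6-methylocta-2,6-dienoate
Product: 8 (2E,6Z)-2-bromo-8-(tert-butyldiphenylsilyloxy)-6-methylocta-2,6-dien-1-ol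
Conditions: iBu2AlH (2.2 equiv), CH2Cl2, −78 °C
Reagents that add atoms: none
Why: 1,2-Reduction of an enoate by iBu2AlH, which leaves the alkenyl bromide and the alkene geometry intact.

**Step 7**
Reactants: 8 (2E,6Z)-2-bromo-8-(tert-butyldiphenylsilyloxy)-6-methylocta-2,6-dien-1-ol
Product: 9 (2E,6Z)-2-bromo-1-(tert-butyldimethylsilyloxy)-8-(tert-butyldiphenylsilyloxy)-6-methylocta-2,6-diene
Conditions: TBSCl, imidazole, CH2Cl2, 23 °C
Reagents that add atoms: tert-butylchlorodimethylsilane, CC(C)(C)[Si](C)(C)Cl
Why: Standard silylation; the TBS ether tolerates tBuLi at −78 °C and can later be removed by mild acid in the presence of the TBDPS ether.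

**Step 8**
Reactants: 10 4-methylpent-3-en-1-ol
Product: 11 4-methylpent-3-enal
Conditions: Dess–Martin periodinane, CH2Cl2, 0 °C; used without storage
Reagents that add atoms: none
Why: Dess–Martin oxidation is non-basic and should deliver the β,γ-unsaturated aldehyde without moving the alkene into conjugation.

**Step 9**
Reactants: 11 4-methylpent-3-enal
Product: 12 6-methylhept-5-en-1-yn-3-ol (racemic)
Conditions: HC≡CMgBr, THF, 0 °C; aq NH4Cl
Reagents that add atoms: ethynylmagnesium bromide, C#C[Mg]Br
Why: Grignard 1,2-addition; the new carbinol centre is left uncontrolled because its information ends in the allene axis, which step 14 destroys.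

**Step 10**
Reactants: 12 6-methylhept-5-en-1-yn-3-ol
Product: 14 ethyl 8-methylnona-3,4,7-trienoate, via ketene acetal 13 (not isolated)
Conditions: MeC(OEt)3, EtCO2H (cat.), 140 °C, EtOH distilled off
Reagents that add atoms: triethyl orthoacetate, CC(OCC)(OCC)OCC
Why: Johnson–Claisen [3,3]-rearrangement of a propargylic ketene acetal, the standard entry to β-allenic esters; it forms the future C4–C5 bond and the 1,3-disubstituted allene in one operation.

**Step 11**
Reactants: 14 ethyl 8-methylnona-3,4,7-trienoate
Product: 15 N-methoxy-N,8-dimethylnona-3,4,7-trienamide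
Conditions: MeNH(OMe)·HCl, AlMe3, CH2Cl2, 0 to 23 °C
Reagents that add atoms: N,O-dimethylhydroxylamine hydrochloride, CNOC.Cl
Why: Aluminium-amide aminolysis (Weinreb amidation) is Lewis acidic rather than basic, so the skipped allenyl CH2 should not be deprotonated.

**Step 12**
Reactants: 9 (2E,6Z)-2-bromo-1-(tert-butyldimethylsilyloxy)-8-(tert-butyldiphenylsilyloxy)-6-methylocta-2,6-diene; 15 N-methoxy-N,8-dimethylnona-3,4,7-trienamide
Product: 18 (10E,14Z)-16-(tert-butyldiphenylsilyloxy)-10-(tert-butyldimethylsilyloxymethyl)-2,14-dimethylhexadeca-2,5,6,10,14-pentaen-9-one, via alkenyllithium 16 (not isolated), via lithium hemiaminal 17 (not isolated)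
Conditions: 9, tBuLi (2.05 equiv), Et2O, −78 °C; 15, −78 °C; AcOH, −78 °C
Reagents that add atoms: none
Why: Br–Li exchange proceeds with retention, and the configurationally stable alkenyllithium should add only once because the chelated adduct 17 survives until the cold acidic quench (Weinreb ketone synthesis).

**Step 13**
Reactants: 18 (10E,14Z)-pentaen-9-one
Product: 19 (9R,10E,14Z)-16-(tert-butyldiphenylsilyloxy)-10-(tert-butyldimethylsilyloxymethyl)-2,14-dimethylhexadeca-2,5,6,10,14-pentaen-9-ol
Conditions: (S)-2-methyl-CBS-oxazaborolidine (0.3 equiv), catecholborane, toluene, −78 °C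
Reagents that add atoms: none
Why: Corey–Bakshi–Shibata reduction; the α-branched alkenyl flank acts as the large group, so the (S)-catalyst should give the (R)-carbinol (the same sense as acetophenone to (R)-1-phenylethanol), and catecholborane at −78 °C should spare the allene and the alkenes.

**Step 14**
Reactants: 19 (9R,10E,14Z)-pentaen-9-ol
Product: 20 (6R)-6-[(2E,6Z)-1-(tert-butyldimethylsilyloxy)-8-(tert-butyldiphenylsilyloxy)-6-methylocta-2,6-dien-2-yl]-3-(4-methylpent-3-en-1-yl)-5,6-dihydro-2H-pyran-2-one
Conditions: Ru3(CO)12 (3 mol %), CO (10 atm), Et3N, 100 °C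
Reagents that add atoms: carbon monoxide, [C-]#[O+]
Why: The reaction type is the Ru3(CO)12-catalysed cyclocarbonylation of allenyl alcohols, which is known to turn 3,4-dien-1-ols into 3-alkyl-5,6-dihydro-2H-pyran-2-ones. Amine-assisted O–H activation and CO insertion into the Ru–O bond should give a hydrido(alkoxycarbonyl)ruthenium species whose carbonyl carbon (future C2) is already held on O1, and migratory insertion of the nearer allene π bond then joins C2 to the central sp carbon C3. This C2–C3 bond closes the six-membered ring, exo to C3=C1' and endo to C3=C4, and is preferred over five-membered closure at C4 because only attack at the central carbon gives a stabilised η3-allylruthenium (C4–C3–C1'). C–H reductive elimination at the exocyclic terminus C1' should then leave the conjugated endocyclic C3=C4 bond, whose geometry is dictated by the ring, and turn the allene terminus into the first CH2 of the 4-methylpent-3-enyl chain. No stereocentre is formed: C6 is a spectator whose C–O bond is never broken, and both axial epimers of 19 converge on the single lactone 20. The step needs chemoselectivity for the allene over three trisubstituted alkenes and for one hydroxyl, which the substrate secures by having the cumulene as its only unhindered, strongly binding ligand for zerovalent ruthenium under CO and by carrying both primary alcohols as silyl ethers.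

**Step 15**
Reactants: 20 bis-silylated lactone
Product: 21 (6R)-6-[(2E,6Z)-8-(tert-butyldiphenylsilyloxy)-1-hydroxy-6-methylocta-2,6-dien-2-yl]-3-(4-methylpent-3-en-1-yl)-5,6-dihydro-2H-pyran-2-one
Conditions: PPTS (0.2 equiv), EtOH, 23 °C
Reagents that add atoms: none
Why: Acid-catalysed solvolysis should remove the primary TBS ether much faster than the TBDPS ether, and it is too mild to open the lactone.

**Step 16**
Reactants: 21 hydroxy lactone
Product: 22 acetate of 21
Conditions: Ac2O, pyridine, DMAP (cat.), CH2Cl2, 0 °C
Reagents that add atoms: acetic anhydride, CC(=O)OC(C)=O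
Why: Standard acetylation of the only free hydroxyl group.

**Step 17**
Reactants: 22 acetate of 21
Product: 23 target CNP0179839.1
Conditions: HF·pyridine, pyridine, THF, 0 to 23 °C
Reagents that add atoms: none
Why: Buffered fluoride desilylation frees the Z allylic alcohol under non-basic conditions, so acetate cleavage or migration and lactone opening should be avoided.

**Compound list**
1 | nerol | CC(C)=CCC/C(C)=C\CO | starting material
2 | neryl tert-butyldiphenylsilyl ether | CC(C)=CCC/C(C)=C\CO[Si](c1ccccc1)(c1ccccc1)C(C)(C)C | intermediate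
3 | 6,7-epoxyneryl tert-butyldiphenylsilyl ether (racemic) | CC1(C)OC1CC/C(C)=C\CO[Si](c1ccccc1)(c1ccccc1)C(C)(C)C | intermediate
4 | (4Z)-6-(tert-butyldiphenylsilyloxy)-4-methylhex-4-enal | O=CCC/C(C)=C\CO[Si](c1ccccc1)(c1ccccc1)C(C)(C)C | intermediate
5 | methyl bis(2,2,2-trifluoroethyl)phosphonoacetate | COC(=O)CP(=O)(OCC(F)(F)F)OCC(F)(F)F | starting material
6 | methyl bromo[bis(2,2,2-trifluoroethoxy)phosphoryl]acetate (racemic) | COC(=O)C(Br)P(=O)(OCC(F)(F)F)OCC(F)(F)F | intermediate
7 | methyl (2E,6Z)-2-bromo-8-(tert-butyldiphenylsilyloxy)-6-methylocta-2,6-dienoate | COC(=O)/C(Br)=C\CC/C(C)=C\CO[Si](c1ccccc1)(c1ccccc1)C(C)(C)C | intermediate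
8 | (2E,6Z)-2-bromo-8-(tert-butyldiphenylsilyloxy)-6-methylocta-2,6-dien-1-ol | OC/C(Br)=C\CC/C(C)=C\CO[Si](c1ccccc1)(c1ccccc1)C(C)(C)C | intermediate
9 | (2E,6Z)-2-bromo-1-(tert-butyldimethylsilyloxy)-8-(tert-butyldiphenylsilyloxy)-6-methylocta-2,6-diene | CC(C)(C)[Si](C)(C)OC/C(Br)=C\CC/C(C)=C\CO[Si](c1ccccc1)(c1ccccc1)C(C)(C)C | intermediate
10 | 4-methylpent-3-en-1-ol | CC(C)=CCCO | starting material
11 | 4-methylpent-3-enal | CC(C)=CCC=O | intermediate
12 | 6-methylhept-5-en-1-yn-3-ol (racemic) | C#CC(O)CC=C(C)C | intermediate
13 | 1-ethoxyvinyl ether of 12 (ketene acetal, not isolated) | C=C(OCC)OC(C#C)CC=C(C)C | intermediate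
14 | ethyl 8-methylnona-3,4,7-trienoate | CCOC(=O)CC=C=CCC=C(C)C | intermediate
15 | N-methoxy-N,8-dimethylnona-3,4,7-trienamide | CON(C)C(=O)CC=C=CCC=C(C)C | intermediate
16 | alkenyllithium from 9, Li trans to the chain (not isolated) | [Li]/C(CO[Si](C)(C)C(C)(C)C)=C/CC/C(C)=C\CO[Si](c1ccccc1)(c1ccccc1)C(C)(C)C | intermediate
17 | lithium N-methoxy-N-methyl hemiaminal adduct of 16 and 15 (not isolated) | [Li]OC(CC=C=CCC=C(C)C)(N(C)OC)/C(CO[Si](C)(C)C(C)(C)C)=C/CC/C(C)=C\CO[Si](c1ccccc1)(c1ccccc1)C(C)(C)C | intermediate
18 | (10E,14Z)-16-(tert-butyldiphenylsilyloxy)-10-(tert-butyldimethylsilyloxymethyl)-2,14-dimethylhexadeca-2,5,6,10,14-pentaen-9-one | CC(C)=CCC=C=CCC(=O)/C(CO[Si](C)(C)C(C)(C)C)=C/CC/C(C)=C\CO[Si](c1ccccc1)(c1ccccc1)C(C)(C)C | intermediate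
19 | (9R,10E,14Z)-16-(tert-butyldiphenylsilyloxy)-10-(tert-butyldimethylsilyloxymethyl)-2,14-dimethylhexadeca-2,5,6,10,14-pentaen-9-ol | CC(C)=CCC=C=CC[C@@H](O)/C(CO[Si](C)(C)C(C)(C)C)=C/CC/C(C)=C\CO[Si](c1ccccc1)(c1ccccc1)C(C)(C)C | intermediate
20 | (6R)-6-[(2E,6Z)-1-(tert-butyldimethylsilyloxy)-8-(tert-butyldiphenylsilyloxy)-6-methylocta-2,6-dien-2-yl]-3-(4-methylpent-3-en-1-yl)-5,6-dihydro-2H-pyran-2-one | CC(C)(C)[Si](C)(C)OC/C(=C\CC/C(C)=C\CO[Si](c1ccccc1)(c1ccccc1)C(C)(C)C)[C@H]1CC=C(CCC=C(C)C)C(=O)O1 | intermediate
21 | (6R)-6-[(2E,6Z)-8-(tert-butyldiphenylsilyloxy)-1-hydroxy-6-methylocta-2,6-dien-2-yl]-3-(4-methylpent-3-en-1-yl)-5,6-dihydro-2H-pyran-2-one | OC/C(=C\CC/C(C)=C\CO[Si](c1ccccc1)(c1ccccc1)C(C)(C)C)[C@H]1CC=C(CCC=C(C)C)C(=O)O1 | intermediate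
22 | acetate of 21 | CC(=O)OC/C(=C\CC/C(C)=C\CO[Si](c1ccccc1)(c1ccccc1)C(C)(C)C)[C@H]1CC=C(CCC=C(C)C)C(=O)O1 | intermediate
23 | (2E,6Z)-8-hydroxy-6-methyl-2-[(2R)-5-(4-methylpent-3-en-1-yl)-6-oxo-3,6-dihydro-2H-pyran-2-yl]octa-2,6-dien-1-yl acetate | CC(=O)OC/C(=C\CC/C(C)=C\CO)[C@H]1CC=C(CCC=C(C)C)C(=O)O1 | target

Total step count: 17. Longest linear sequence: 12 steps (1–3, 5–7, 12–17, from nerol).

**Steps most likely to fail**

**Step 14.**
- What may go wrong: hydrogen may be delivered to ring carbon C4 instead of C1', ruthenium hydrides may shift the trisubstituted alkenes or redox-isomerise the allylic carbinol, or turnover may be slow on the 1,3-disubstituted allene.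
- Fallback: it sets out from 9 and comes back at 20. The ring is closed at C3=C4 by metathesis instead of at the carbonyl carbon.
- Carbinol partner: Br–Li exchange of 9 (tBuLi, Et2O, −78 °C) and formylation with DMF should give the silyloxymethyl enal F1. Brown allylation with (+)-Ipc2B(allyl) (from (−)-α-pinene) should give the (R)-homoallylic alcohol F2.
- Acid partner: triethyl phosphonoacetate is alkylated with 5-bromo-2-methylpent-2-ene (NaH, DMF) to the alkylated phosphonate F3. HWE methylenation with aqueous formaldehyde and K2CO3 gives the acrylate ester F4, and LiOH gives the acrylic acid F5.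
- Ring closure: Steglich esterification of F2 with F5 (DCC, DMAP) gives the diene ester F6. Ring-closing metathesis with the second-generation Grubbs catalyst (toluene, 80 °C) should give 20.

**Step 12.**
- What may go wrong: the alkenyllithium may enolise the doubly activated CH2 of 15, with drift of the allene into conjugation. The silyl group in 16 may also migrate from O to C before the amide is consumed.
- Fallback: it sets out from 9 and 14 and comes back at 19, so it also bypasses step 13. A weakly basic organochromium addition to an aldehyde replaces the organolithium acylation.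
- Sequence: half-reduction of 14 (iBu2AlH, 1.0 equiv, toluene, −78 °C) gives the allenic aldehyde F7. A catalytic asymmetric Nozaki–Hiyama–Kishi coupling of 9 with F7 should then give 19 directly. The conditions are CrCl2 with a chiral oxazoline–sulfonamide ligand, NiCl2(2,9-dimethyl-1,10-phenanthroline), Mn, Cp2ZrCl2 and LiCl in MeCN. The ligand antipode that delivers the (R)-carbinol is fixed by a Mosher ester check.

**Step 13.**
- What may go wrong: facial selectivity may be poor because both ketone flanks are long chains, and uncatalysed reduction or hydroboration of the allene may compete.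

**Further compounds**
F1 | step 14 | silyloxymethyl enal, (2E,6Z)-8-(tert-butyldiphenylsilyloxy)-2-(tert-butyldimethylsilyloxymethyl)-6-methylocta-2,6-dienal | O=C/C(CO[Si](C)(C)C(C)(C)C)=C/CC/C(C)=C\CO[Si](c1ccccc1)(c1ccccc1)C(C)(C)C
F2 | step 14 | (R)-homoallylic alcohol, (4R,5E,9Z)-11-(tert-butyldiphenylsilyloxy)-5-(tert-butyldimethylsilyloxymethyl)-9-methylundeca-1,5,9-trien-4-ol | C=CC[C@@H](O)/C(CO[Si](C)(C)C(C)(C)C)=C/CC/C(C)=C\CO[Si](c1ccccc1)(c1ccccc1)C(C)(C)C
F3 | step 14 | alkylated phosphonate, ethyl 2-(diethoxyphosphoryl)-6-methylhept-5-enoate | CCOC(=O)C(CCC=C(C)C)P(=O)(OCC)OCC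
F4 | step 14 | acrylate ester, ethyl 6-methyl-2-methylidenehept-5-enoate | C=C(CCC=C(C)C)C(=O)OCC
F5 | step 14 | acrylic acid, 6-methyl-2-methylidenehept-5-enoic acid | C=C(CCC=C(C)C)C(=O)O
F6 | step 14 | diene ester, 6-methyl-2-methylidenehept-5-enoate of F2 | C=CC[C@@H](OC(=O)C(=C)CCC=C(C)C)/C(CO[Si](C)(C)C(C)(C)C)=C/CC/C(C)=C\CO[Si](c1ccccc1)(c1ccccc1)C(C)(C)C
F7 | step 12 | allenic aldehyde, 8-methylnona-3,4,7-trienal | O=CCC=C=CCC=C(C)C
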